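The data are simulated from invented constants, noise included.

The question is how much substrate and target the dawn flask holds at 20 min, well beyond its last reading at 6.00 min.

all flasks: substrate 10 mM; free catalyst 0.15 mM

| charge | reagent | remark | time |
|---|---|---|---|
| dawn | 10 mM | the very flask that is asked about, followed so far |  |
| noon | 6.7 mM | run made earlier |  |
| flask | 10.0 mM |  | 20 min |

| run | time / min | target / % | substrate / % |
|---|---|---|---|
| dawn | 0.333 | 2.1 | 97.0 |
| dawn | 1.00 | 7.4 | 90.9 |
| dawn | 1.50 | 11.7 | 87.1 |
| dawn | 2.50 | 19.3 | 80.2 |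
| dawn | 4.00 | 28.7 | 69.7 |
| dawn | 5.00 | 35.4 | 63.8 |
| dawn | 6.00 | 41.0 | 57.7 |
| noon | 0.667 | 3.4 | 95.1 |
| noon | 1.00 | 6.4 | 92.4 |
| noon | 1.33 | 7.9 | 90.6 |
| noon | 2.50 | 15.1 | 84.6 |
| noon | 3.00 | 16.7 | 81.8 |
| noon | 5.00 | 26.6 | 71.6 |
| noon | 8.00 | 37.1 | 61.2 |

(each reading ± 0.3 percentage points)

- concentration of target at 20 min, in mM
- concentration of substrate at 20 min, in mM



1. Go to logarithms. Between 1.00 min and 6.00 min the dawn substrate falls by 0.197 powers of ten. That reads 25.3 min as the decade time, the minutes the substrate needs to lose one power of ten.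

2. Weigh the last reading. The reach of 14.0 min spans 0.553 powers of ten. The scatter of 0.3 percentage points on 57.7% passes into the answer as a share of 0.520%, which is small.

3. Weigh the decade time. Its share of error returns 1.27 times over in the answer, so, share for share, it weighs more than the last reading.

4. Weigh the reagent charge. The noon decade time reads 39.1 min, 1.55 times dawn's, and the dawn charge of reagent is 1.49 times noon's. The asked flask is dawn itself, so this charge needs no correction.

5. Weigh the gap. At 6.00 min, substrate lost exceeds target by 1.30% of the charge, which moves the target by 0.130 mM and needs no fine knowledge.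

6. Reckon. Lower the last reading by the reach: substrate 1.62 mM, target 8.25 mM.

The forecast, a little apart from this, says 1.7 mM and 8.2 mM, holding that “the rate tracks reagent, roughly first order”.

    substrate + free catalyst ⇌ catalyst intermediate A (K = 1200 L mol⁻¹, k = 2800 L mol⁻¹ min⁻¹)
    reagent + catalyst intermediate A ⇌ catalyst intermediate B (K = 1000 L mol⁻¹, k = 1100 L mol⁻¹ min⁻¹)
    catalyst intermediate B ⇌ by-product + catalyst intermediate C (K = 0.0210 M, k = 150 min⁻¹)
    catalyst intermediate C → free catalyst + target (k = 30.0 min⁻¹)
    reagent → decomposition product (k = 5.50 × 10⁻⁴ min⁻¹)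

The flask holds 1.70 mM of substrate and 8.21 mM of target at 20 min. Catalyst intermediate A in this flask then holds 50.6% of the catalyst charged, more than free catalyst at 44.4%. Now carry the decade time over a shorter reach, from the last reading to 8.00 min: it gives 4.81 mM of substrate, and the same flask stopped at that time holds 4.89 mM.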